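The numbers in the tables were computed on assumed constants; noise was put on by code.

If you would rather lean on readings than on a scheme, you can judge these set-ups from the columns of the earlier closed-flask runs.

| flask | starting material | reagent | capture agent | remark | time |
|---|---|---|---|---|---|
| green | 0.050 M | 1.1 equiv | 2.5 mM | run made earlier |  |
| ochre | 0.075 M | 1.1 equiv | 2.5 mM | run made earlier |  |
| summer | 0.050 M | 1.10 equiv (fed, over 2.50 h) | 2.50 mM | a stirred flask in which reagent is dosed at a steady rate over 2.50 h without added volume, worked up at 2.5 h | 2.5 h |
| midnight | 0.050 M | 1.10 equiv | 2.50 mM | a single well-mixed tank run continuously and read at steady state, 2.5 h in it on average |  |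
| noon | 0.050 M (fed, over 2.50 h) | 1.10 equiv | 2.50 mM | a stirred flask in which starting material is dosed at a steady rate over 2.50 h without added volume, worked up at 2.5 h | 2.5 h |
| dawn | 0.050 M | 1.10 equiv | 2.50 mM | a closed flask charged with all of it at once and left for 2.5 h | 2.5 h |

- green (time / h: target / %, starting material / %): 0.333: 12.5, 37.5; 0.833: 37.0, 8.5; 1.50: 57.0, 0.8; 2.50: 71.9, 0.3
- ochre (time / min: target / %, starting material / %): 6.00: 2.4, 75.0; 15.0: 11.3, 47.5; 30.0: 28.8, 22.5; 50.0: 46.8, 7.7

(readings scatter by 0.3 percentage points)

- the stated concentrations are those of everything mixed, before any reaction; amounts are the same in each set-up
- the feed brings no volume worth counting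
- the earlier runs were made in a closed, stirred flask

- the set-up with the highest amount of target at the outlet or at the end, in percent of the starting material put in ("none" if the first two lie within 2 percentage points) (summer / midnight / noon / dawn / none)
- amount of target at the outlet or at the end, in percent of the starting material put in, summer
- amount of target at the outlet or at the end, in percent of the starting material put in, midnight
- amount of target at the outlet or at the end, in percent of the starting material put in, noon
- amount of target at the outlet or at the end, in percent of the starting material put in, dawn

Start with the starting-material column. In the green run it falls from 37.5% to 8.5% between 0.333 h and 0.833 h, a loss constant of 2.97 h⁻¹. In the more concentrated ochre run it falls from 75.0% to 7.7% between 6.00 min and 50.0 min, which gives 3.10 h⁻¹, close to the green value. The loss looks first-order, so freeze it and carry the half-time of the starting material, the time in which it falls to half at either concentration: 0.233 h.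

Now set target beside it. At 0.833 h in the green run, about half of the charge is in neither column. That gap is 54.5%, and it shrinks to 27.8% by 2.50 h, about half in 1.67 h, a span much longer than the half-time of the starting material. So something unseen stands in the gap, and in the green run its slower uptake is the rate-limiting step from 1.50 h on, when the starting material reads 0.8%.

Read the same moment across the runs: at 50.0 min, ochre has 7.7% starting material against 8.5% in green, but more target, 46.8% against 37.0%. The slow stage therefore quickens with concentration, and I take its partner to be the reagent.

My reckoning follows. Dawn is the green charge in the same kind of flask for the same time, so I put it at 71.9%. In summer, the reagent fed so far averages half of its charge over the dosing. In noon, the last portions enter with less than 0.233 h left. In midnight, the frozen constant leaves 11.9% of the starting material at the outlet, more than the 0.3% of green at 2.50 h. I name dawn as best.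

The forecast also names dawn, with 53.5% for summer, 52.2% for midnight, 46.3% for noon and 71.9% for dawn, and says of summer: “reagent starves the second step”.

The flask gives dawn as best, with 71.7% there, 54.7% for summer, 52.0% for midnight and 46.2% for noon.

    starting material → open intermediate (k = 0.0490 min⁻¹)
    reagent + open intermediate → target (k = 0.390 L mol⁻¹ min⁻¹)
    open intermediate + capture agent → trapped intermediate (k = 1.50 L mol⁻¹ min⁻¹)
    starting material + open intermediate → side product (k = 0.0300 L mol⁻¹ min⁻¹)

In dawn, the carried half-time of the starting material, 0.233 h, is shorter than 0.54 h, the half-life of the open intermediate by the reagent step alone with the other concentrations as charged, and that in turn is shorter than the 3.1 h by the capture step alone. In midnight, the frozen constant gave 11.9%, and the tank holds 11.9% of the starting material at its outlet.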